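The vessel is closed and stirred; E and Z meet on Q and give L.

| flask | E | Z | Q | time |
|---|---|---|---|---|
| north-east | 0.500 M | 1.25 M | 0.0500 M |  |
| south-west | 0.300 M | 1.05 M | 0.0500 M |  |
| south-east | 0.750 M | 1.25 M | 0.0500 M |  |
| south | 0.250 M | 1.25 M | 0.100 M | 34 min |

| run | time / min | [L] / M |
|---|---|---|
| north-east run | 4.9 | 0.0722 |
| north-east run | 9.7 | 0.1288 |
| north-east run | 15 | 0.1673 |
| north-east run | 19 | 0.1873 |
| north-east run | 24 | 0.2060 |
| north-east run | 29 | 0.2160 |
| north-east run | 34 | 0.2247 |
| south-west run | 4.9 | 0.0426 |
| south-west run | 9.7 | 0.0745 |
| south-west run | 15 | 0.0995 |
| south-west run | 19 | 0.1119 |
| south-west run | 24 | 0.1178 |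
| south-west run | 29 | 0.1269 |
| south-west run | 34 | 0.1293 |
| south-east run | 4.9 | 0.0950 |
| south-east run | 9.7 | 0.1667 |
| south-east run | 15 | 0.2217 |
| south-east run | 19 | 0.2479 |
| south-east run | 24 | 0.2758 |
| south-east run | 29 | 0.2926 |
| south-east run | 34 | 0.3043 |

(readings scatter by 0.002 M)

- Overall: E + Z -> L, with Q as catalyst.
- Constant volume, constant temperature.
- What is held in complexes is read along with the free species.
- "The second partner" is Z.
- An order is taken over about fifteen percent of the charge, up and down.

- the power of [Z] that the first rate follows, about the charge of the north-east run; measure it at two percent of E made into L
- the power of [E] that the first rate follows, about the charge of the north-east run; measure it at two percent of E made into L (one fixed amount of L, the same in the runs compared)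
- L in the south run at 34 min, as a share of the E charged

Every curve bends over, and the question is what a doubled Q does to that bend. E is the limiting reagent, since the smallest Z charge stands above the largest E charge. Z does not stay steady, for the L of the last north-east reading alone equals 18.0 % of the Z charged in that run, but as a rough first step I hold it constant (pseudo-first-order). Then d ln[E]/dt is minus a constant times active Q, and it integrates at once: ln of E charged over E left equals that constant times the time integral of active Q. I take E left as the charge less L. In the north-east run at 34 min this gives 0.597; I call this number the reach, the logarithm of E charged over E charged less L.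

Two extremes can be solved in the head. If the bend is an equilibrium, Q hastens it without moving it, and the south run stays close to the north-east share, 44.9 %. If instead Q is dying and L stays, I assume the reach scales with Q charged. The first readings of the south-east and north-east runs put the order in E near 0.677, so the leaner E of the south run lifts it further, to 1.49, a share of 77.5 %. I have not tested these two pictures against the readings, and any undoing of L pulls the second figure down, so as a rough estimate I take the middle, 61.2 %.

The forecast gives 0.9 for Z, 0.65 for E and 52 % for the south run, reasoning that “Doubled Q means equilibrium is reached by 34 min”. Its share is lower than mine.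

The flask gives 1.0 for Z, 0.65 for E and 65.1 % for the south run.

    Q + E ⇌ QE, settled at all times (1.370 /M)
    QE + Z → L + Q (0.7500 /M/min)
    L + Z → G (0.009060 /M/min)
    Q → Rx (0.04536 /min)

Read from L, the south run has a reach of 1.05, less than my scaled figure. The main reason for the shortfall is the passing of L and Z into G, which costs 18 percentage points in the south run and hides E that has in fact turned. The simulated south run without that step ends at 82.8 %, a reach of 1.76, more than the 1.49 I scaled.

The runs are calculated with constants of no real substance; noise was put on by code.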